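## Retrosynthetic overview

1. Target ⇐ MOM removal ⇐ mono-O-methylation of a C2-symmetric [7.7]paracyclophane diol ⇐ diimide reduction of its (E,E)-diene.
2. The 22-membered ring (the only ring made; both arenes come from resorcinol) ⇐ head-to-tail metathesis cyclodimerization of one monomer carrying a vinyl group on C7 and an allyl group on C3.
3. C7 and the aryl–C7 bond ⇐ ortho-lithiation between the two OMOM groups, then a copper-catalysed enantioselective SN2′ arylation of an (E)-hept-2-enyl phosphate (new).
4. Aryl–C1 bond and C1 ⇐ key stereospecific 1,2-shift: the aryl group migrates from boron to carbon in the boronate made from a meta-borylated resorcinol ether and a sparteine-lithiated carbamate. The C–B bond then masks the C1 hydroxyl while C3–OH is inverted to C3–Cl, and is oxidised last.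
5. Aryl boronate ⇐ iridium C–H borylation of bis-MOM resorcinol; carbamate ⇐ Krische allylation of propane-1,3-diol.

Assumption: bridge atoms are numbered C1 (carbinol carbon) to C7 (butyl-bearing carbon); in the two catalytic asymmetric steps (3 and 11) the ligand antipode used is the one that gives the stated configuration.

## Route

Step 1
Reactants: 1 resorcinol
Product: 2 1,3-bis(methoxymethoxy)benzene
Conditions: NaH (2.4 equiv), MOMCl (2.4 equiv), DMF, 0 °C → rt
Reagents that add atoms: chloromethyl methyl ether (MOMCl), COCCl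
Why: Double Williamson O-alkylation of the bis-phenoxide; MOM directs the later ortho-lithiation, survives organolithiums and comes off under mild acid.

Step 2
Reactants: 2 1,3-bis(methoxymethoxy)benzene
Product: 3 2-[3,5-bis(methoxymethoxy)phenyl]-4,4,5,5-tetramethyl-1,3,2-dioxaborolane
Conditions: [Ir(OMe)(cod)]2 (1.5 mol %), 4,4′-di-tert-butyl-2,2′-bipyridine (3 mol %), B2pin2 (1.0 equiv), THF, 80 °C
Reagents that add atoms: bis(pinacolato)diboron, CC1(C)OB(OC1(C)C)B1OC(C)(C)C(C)(C)O1
Why: Sterically controlled iridium-catalysed C–H borylation (Hartwig–Miyaura type) attacks the only C–H without an ortho substituent, C5, a position electrophilic substitution cannot reach.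

Step 3
Reactants: 4 propane-1,3-diol, 5 allyl acetate
Product: 6 (3R)-hex-5-ene-1,3-diol
Conditions: [Ir(cod)Cl]2 (2.5 mol %), (R)-Cl,MeO-BIPHEP (5 mol %), 4-chloro-3-nitrobenzoic acid (10 mol %), Cs2CO3 (20 mol %), 4 (4 equiv), THF, 100 °C (sealed)
Reagents that add atoms: none
Why: Krische iridium-catalysed transfer-hydrogenative carbonyl allylation: the diol is dehydrogenated in situ to 3-hydroxypropanal, which the chiral π-allyl iridium complex allylates on its Re face to set C3 as R; excess diol suppresses double allylation.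

Step 4
Reactants: 6 (3R)-hex-5-ene-1,3-diol
Product: 7 (3R)-3-hydroxyhex-5-en-1-yl N,N-diisopropylcarbamate
Conditions: i-Pr2NCOCl (1.05 equiv), Et3N, CH2Cl2, 40 °C
Reagents that add atoms: N,N-diisopropylcarbamoyl chloride, CC(C)N(C(C)C)C(=O)Cl
Why: Chemoselective O-carbamoylation: the bulky carbamoyl chloride acylates the primary hydroxyl much faster than the secondary one, installing the Hoppe directing and leaving group.

Step 5
Reactants: 7 (3R)-3-hydroxyhex-5-en-1-yl N,N-diisopropylcarbamate
Product: 8 (3R)-3-[(tert-butyldimethylsilyl)oxy]hex-5-en-1-yl N,N-diisopropylcarbamate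
Conditions: TBSCl, imidazole, DMF, rt
Reagents that add atoms: tert-butyldimethylsilyl chloride, CC(C)(C)[Si](C)(C)Cl
Why: Standard silylation; the γ-OTBS group is not a leaving group for the later carbanion and is too bulky for silyl migration at −78 °C.

Step 6 (key step)
Reactants: 8 (3R)-3-[(tert-butyldimethylsilyl)oxy]hex-5-en-1-yl N,N-diisopropylcarbamate, 3 2-[3,5-bis(methoxymethoxy)phenyl]-4,4,5,5-tetramethyl-1,3,2-dioxaborolane
Product: 11 2-[(1S,3S)-1-[3,5-bis(methoxymethoxy)phenyl]-3-[(tert-butyldimethylsilyl)oxy]hex-5-en-1-yl]-4,4,5,5-tetramethyl-1,3,2-dioxaborolane (C3 geometry unchanged from 8; its descriptor changes by priority only), via lithiated carbamate 9 (not isolated), via lithium boronate complex 10 (not isolated)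
Conditions: s-BuLi (1.3 equiv), (+)-sparteine (1.3 equiv), Et2O, −78 °C, 5 h; 3 (1.0 equiv), −78 °C, 1 h; then 35 °C, 12 h
Reagents that add atoms: none
Why: Hoppe deprotonation with s-BuLi/(+)-sparteine removes the pro-R hydrogen to give configurationally stable (1R)-9, which adds to the boron of 3 with retention, and on warming the aryl group makes an antiperiplanar, stereoinvertive 1,2-shift from boron to carbon with loss of the carbamate (Aggarwal lithiation–borylation, a Matteson-type 1,2-metallate rearrangement), forming the aryl–C1 bond and fixing C1 in the target geometry.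

Step 7
Reactants: 11 2-[(1S,3S)-1-[3,5-bis(methoxymethoxy)phenyl]-3-[(tert-butyldimethylsilyl)oxy]hex-5-en-1-yl]-4,4,5,5-tetramethyl-1,3,2-dioxaborolane
Product: 12 (4S,6S)-6-[3,5-bis(methoxymethoxy)phenyl]-6-(4,4,5,5-tetramethyl-1,3,2-dioxaborolan-2-yl)hex-1-en-4-ol
Conditions: HF·pyridine, pyridine, THF, 0 °C → rt
Reagents that add atoms: none
Why: Buffered fluoride desilylation; the acidic medium leaves the aryl MOM ethers intact and, without free fluoride or base, does not protodeboronate the benzylic C–B bond that keeps C1 masked.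

Step 8
Reactants: 12 (4S,6S)-6-[3,5-bis(methoxymethoxy)phenyl]-6-(4,4,5,5-tetramethyl-1,3,2-dioxaborolan-2-yl)hex-1-en-4-ol
Product: 13 2-[(1S,3R)-1-[3,5-bis(methoxymethoxy)phenyl]-3-chlorohex-5-en-1-yl]-4,4,5,5-tetramethyl-1,3,2-dioxaborolane
Conditions: PPh3 (2 equiv), CCl4 (5 equiv), CH2Cl2, 40 °C
Reagents that add atoms: carbon tetrachloride, ClC(Cl)(Cl)Cl
Why: Appel reaction: chloride displaces the alkoxyphosphonium ion by SN2 with inversion at C3, giving the target C–Cl geometry (1,3-syn to the C1 heteroatom), while C1 is still a C–B bond that can neither be chlorinated nor ionise.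

Step 9
Reactants: 13 2-[(1S,3R)-1-[3,5-bis(methoxymethoxy)phenyl]-3-chlorohex-5-en-1-yl]-4,4,5,5-tetramethyl-1,3,2-dioxaborolane
Product: 14 (1S,3S)-1-[3,5-bis(methoxymethoxy)phenyl]-3-chlorohex-5-en-1-ol
Conditions: NaBO3·4H2O (5 equiv), THF/H2O 1:1, rt
Reagents that add atoms: sodium perborate, O=BO[O-].[Na+]
Why: Boronate oxidation: the peroxide adds to boron and the benzylic carbon migrates from B to O with retention (a second 1,2-shift), revealing the (S)-carbinol without disturbing the secondary chloride.

Step 10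
Reactants: 15 (2E)-hept-2-en-1-ol
Product: 16 diethyl (2E)-hept-2-en-1-yl phosphate
Conditions: NaH, THF, 0 °C; ClP(O)(OEt)2, 0 °C → rt
Reagents that add atoms: diethyl chlorophosphate, CCOP(=O)(Cl)OCC
Why: O-Phosphorylation of the allylic alkoxide gives the leaving group suited to copper-catalysed SN2′ substitution.

Step 11 (new transformation)
Reactants: 14 (1S,3S)-1-[3,5-bis(methoxymethoxy)phenyl]-3-chlorohex-5-en-1-ol, 16 diethyl (2E)-hept-2-en-1-yl phosphate
Product: 19 (1S,3S)-3-chloro-1-{4-[(3R)-hept-1-en-3-yl]-3,5-bis(methoxymethoxy)phenyl}hex-5-en-1-ol, via dilithio alkoxide-aryllithium 17 (not isolated), via bis(diethylaluminium) reagent 18 (not isolated)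
Conditions: n-BuLi (2.1 equiv), THF, −78 → −20 °C; Et2AlCl (2.1 equiv), −78 °C → rt; 16 (1.5 equiv), CuCl2·2H2O (5 mol %), chiral sulfonate-bearing imidazolinium salt L1 [(4S,5S)-4,5-diphenyl-1-mesityl-3-(2-sulfonatophenyl)imidazolinium or its antipode] (5.5 mol %), THF, −30 °C → rt; aq. potassium sodium tartrate
Reagents that add atoms: none
Why: Proposed new method: after O–H deprotonation, directed ortho-metalation occurs at the only position flanked by two OMOM groups, and Li→Al exchange gives the aryl(diethyl)aluminium 18, which enters a chiral NHC–copper cycle (the divalent copper salt is reduced in situ to monovalent copper): aryl transfer from Al to Cu, anti-SN2′ oxidative addition to the phosphate (its P=O held by the Lewis-acidic Al/Li bridged to the ligand sulfonate) and reductive elimination from the trivalent copper allyl at the butyl-bearing γ-carbon, the ligand choosing the alkene face so that C7 is R; the closest known reaction type is the NHC–copper-catalysed enantioselective allylic substitution of (E)-allylic phosphates with diethyl(aryl)aluminium reagents, shown so far for aryl groups with at most one ortho substituent and no metal alkoxide or alkyl chloride in the nucleophile.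

Step 12
Reactants: 19 (1S,3S)-3-chloro-1-{4-[(3R)-hept-1-en-3-yl]-3,5-bis(methoxymethoxy)phenyl}hex-5-en-1-ol (two molecules)
Product: 20 C2-symmetric [7.7]paracyclophane (E,E)-diene diol: head-to-tail cyclodimer with each bridge Ar–C7H(Bu)–C6H=C5H–C4H2–C3HCl–C2H2–C1H(OH)–Ar′ (1S,3S,7R), four OMOM groups ortho to the C7-bearing carbons
Conditions: RuCl2(H2IMes)(=CH-C6H4-2-OiPr) (second-generation Hoveyda–Grubbs catalyst, 2 × 5 mol %), 1,4-benzoquinone (10 mol %), toluene (5 mM), 60 °C, Ar purge
Reagents that add atoms: none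
Why: Olefin cross-metathesis/ring-closing metathesis cyclodimerization: the unhindered allyl terminus pairs with the hindered vinyl terminus (vinyl–vinyl coupling is disfavoured and a head-to-head ring would be strained), and reversibility funnels material to the strain-free 22-membered head-to-tail (E,E)-diene, a mode precedented for [7.7]paracyclophanes; no stereocentre is touched and benzoquinone suppresses Ru–H isomerisation at C7.

Step 13
Reactants: 20 [7.7]paracyclophane (E,E)-diene diol
Product: 21 saturated C2-symmetric [7.7]paracyclophane diol tetrakis(MOM ether) (1S,3S,7R in both bridges)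
Conditions: 2-nitrobenzenesulfonyl hydrazide (20 equiv, in portions), Et3N, CH2Cl2, rt
Reagents that add atoms: none
Why: Diimide reduction transfers H2 in a concerted syn fashion without a metal hydride, so the allylic benzylic C7 centres cannot isomerise and the C–Cl, benzylic C–O and MOM groups are untouched.

Step 14
Reactants: 21 saturated [7.7]paracyclophane diol tetrakis(MOM ether)
Product: 22 mono-methyl ether of 21 (one C1–OMe, one C1–OH)
Conditions: KN(SiMe3)2 (1.0 equiv), THF, −78 °C; MeOTf (1.0 equiv), −78 → −40 °C; recovered 21 recycled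
Reagents that add atoms: methyl trifluoromethanesulfonate, COS(=O)(=O)C(F)(F)F
Why: Statistical Williamson mono-etherification: the two hydroxyls of C2-symmetric 21 are homotopic, so only one mono-ether can form (about 50 % at most per pass), and at −78 °C the γ-chloro alkoxide is methylated before it can close to an oxetane or eliminate.

Step 15
Reactants: 22 mono-methyl ether tetrakis(MOM ether)
Product: 23 target
Conditions: HCl (1.25 M in MeOH), THF, 0 °C → rt
Reagents that add atoms: none
Why: Acid-catalysed acetal methanolysis removes the four aryl MOM groups; the benzylic ether and alcohol, flanked by meta-oxygens, do not ionise under these conditions and the secondary chlorides are inert.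

## Compound list

1 | resorcinol | Oc1cccc(O)c1 | starting material
2 | 1,3-bis(methoxymethoxy)benzene | COCOc1cccc(OCOC)c1 | intermediate
3 | 2-[3,5-bis(methoxymethoxy)phenyl]-4,4,5,5-tetramethyl-1,3,2-dioxaborolane | COCOc1cc(cc(OCOC)c1)B1OC(C)(C)C(C)(C)O1 | intermediate
4 | propane-1,3-diol | OCCCO | starting material
5 | allyl acetate | CC(=O)OCC=C | starting material
6 | (3R)-hex-5-ene-1,3-diol | C=CC[C@@H](O)CCO | intermediate
7 | (3R)-3-hydroxyhex-5-en-1-yl N,N-diisopropylcarbamate | C=CC[C@@H](O)CCOC(=O)N(C(C)C)C(C)C | intermediate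
8 | (3R)-3-[(tert-butyldimethylsilyl)oxy]hex-5-en-1-yl N,N-diisopropylcarbamate | C=CC[C@@H](O[Si](C)(C)C(C)(C)C)CCOC(=O)N(C(C)C)C(C)C | intermediate
9 | (1R,3R)-1-lithio-3-[(tert-butyldimethylsilyl)oxy]hex-5-en-1-yl N,N-diisopropylcarbamate (sparteine-bound) | C=CC[C@@H](O[Si](C)(C)C(C)(C)C)C[C@@H]([Li])OC(=O)N(C(C)C)C(C)C | intermediate
10 | lithium boronate complex: boron carries the aryl group of 3, the pinacolato ligand and C1 of 9 (still bearing the carbamate) | C=CC[C@@H](O[Si](C)(C)C(C)(C)C)C[C@H](OC(=O)N(C(C)C)C(C)C)[B-]1(OC(C)(C)C(C)(C)O1)c1cc(OCOC)cc(OCOC)c1.[Li+] | intermediate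
11 | 2-[(1S,3S)-1-[3,5-bis(methoxymethoxy)phenyl]-3-[(tert-butyldimethylsilyl)oxy]hex-5-en-1-yl]-4,4,5,5-tetramethyl-1,3,2-dioxaborolane | C=CC[C@@H](O[Si](C)(C)C(C)(C)C)C[C@H](B1OC(C)(C)C(C)(C)O1)c1cc(OCOC)cc(OCOC)c1 | intermediate
12 | (4S,6S)-6-[3,5-bis(methoxymethoxy)phenyl]-6-(4,4,5,5-tetramethyl-1,3,2-dioxaborolan-2-yl)hex-1-en-4-ol | C=CC[C@@H](O)C[C@H](B1OC(C)(C)C(C)(C)O1)c1cc(OCOC)cc(OCOC)c1 | intermediate
13 | 2-[(1S,3R)-1-[3,5-bis(methoxymethoxy)phenyl]-3-chlorohex-5-en-1-yl]-4,4,5,5-tetramethyl-1,3,2-dioxaborolane | C=CC[C@H](Cl)C[C@H](B1OC(C)(C)C(C)(C)O1)c1cc(OCOC)cc(OCOC)c1 | intermediate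
14 | (1S,3S)-1-[3,5-bis(methoxymethoxy)phenyl]-3-chlorohex-5-en-1-ol | C=CC[C@H](Cl)C[C@H](O)c1cc(OCOC)cc(OCOC)c1 | intermediate
15 | (2E)-hept-2-en-1-ol | CCCC/C=C/CO | starting material
16 | diethyl (2E)-hept-2-en-1-yl phosphate | CCCC/C=C/COP(=O)(OCC)OCC | intermediate
17 | dilithio species of 14 (lithium alkoxide, aryllithium at the carbon between the two OMOM groups) | C=CC[C@H](Cl)C[C@H](O[Li])c1cc(OCOC)c([Li])c(OCOC)c1 | intermediate
18 | bis(diethylaluminium) species of 14 (O–AlEt2 and aryl–AlEt2) | C=CC[C@H](Cl)C[C@H](O[Al](CC)CC)c1cc(OCOC)c([Al](CC)CC)c(OCOC)c1 | intermediate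
19 | (1S,3S)-3-chloro-1-{4-[(3R)-hept-1-en-3-yl]-3,5-bis(methoxymethoxy)phenyl}hex-5-en-1-ol | C=CC[C@H](Cl)C[C@H](O)c1cc(OCOC)c([C@H](CCCC)C=C)c(OCOC)c1 | intermediate
20 | [7.7]paracyclophane (E,E)-diene diol, tetrakis(MOM ether), 1S,3S,7R in both bridges | CCCC[C@@H]1/C=C/C[C@H](Cl)C[C@H](O)c2cc(OCOC)c(c(OCOC)c2)[C@H](CCCC)/C=C/C[C@H](Cl)C[C@H](O)c2cc(OCOC)c1c(OCOC)c2 | intermediate
21 | saturated [7.7]paracyclophane diol, tetrakis(MOM ether) | CCCC[C@@H]1CCC[C@H](Cl)C[C@H](O)c2cc(OCOC)c(c(OCOC)c2)[C@H](CCCC)CCC[C@H](Cl)C[C@H](O)c2cc(OCOC)c1c(OCOC)c2 | intermediate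
22 | mono-methyl ether of 21 | CCCC[C@@H]1CCC[C@H](Cl)C[C@H](OC)c2cc(OCOC)c(c(OCOC)c2)[C@H](CCCC)CCC[C@H](Cl)C[C@H](O)c2cc(OCOC)c1c(OCOC)c2 | intermediate
23 | target | CCCC[C@@H]1CCC[C@H](Cl)C[C@H](OC)c2cc(O)c(c(O)c2)[C@H](CCCC)CCC[C@H](Cl)C[C@H](O)c2cc(O)c1c(O)c2 | target

## Step count and risks

Total steps: 15. Longest linear sequence: 12 (from propane-1,3-diol 4: steps 3–9 and 11–15).

Three steps most likely to fail:

**Step 11 (the proposed new arylation).** Risks: competing lithiation next to the benzylic alkoxide, attack of n-BuLi on the secondary chloride, and poor turnover or selectivity with a di-ortho-substituted aryl group. Fallback with known chemistry, setting out from 14: dilithiate as in step 11 and add MgBr2·OEt2 to give the bis(bromomagnesium) aryl Grignard reagent F3. In the presence of CuBr·SMe2, F3 substitutes (2R,3E)-oct-3-en-2-yl pyridine-2-carboxylate F2 in a picolinate-directed anti-SN2′ reaction with 1,3-chirality transfer (known for 2,6-dialkoxyaryl copper reagents). F2 is made with picolinic acid, DCC and DMAP from (2R,3E)-oct-3-en-2-ol F1, itself obtained from (E)-hept-2-enal by Ti(OiPr)4/chiral bis-sulfonamide-catalysed Me2Zn addition. The coupling gives (1S,3S)-3-chloro-1-{3,5-bis(methoxymethoxy)-4-[(2E,4R)-oct-2-en-4-yl]phenyl}hex-5-en-1-ol F4, the (E)-propenyl analogue of 19. Under the step 12 conditions F4 cyclodimerizes with loss of propene and comes back to the route at 20.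

**Step 12 (cyclodimerization).** Risks: the vinyl group next to the di-ortho-substituted aryl ring is a sluggish metathesis partner, and oligomers may compete. Fallback, setting out from 19: two molecules of 19 are joined through their C1 hydroxyls with decanedioyl dichloride (0.5 equiv, pyridine, DMAP) to give the decanedioate-tethered bis-monomer F5. Both ring closures are then intramolecular; double ring-closing metathesis with the same ruthenium catalyst at 1 mM gives the tethered macrobicyclic diene F6. K2CO3 in MeOH removes the tether, and the route is rejoined at 20.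

**Step 14 (statistical mono-methylation).** Risks: at most about half of the material is converted per pass, and over-methylation or base-induced loss of the γ-chloride would cost late-stage material. Fallback, setting out from 19: half of the monomer is O-methylated before ring formation (KN(SiMe3)2, MeOTf, THF, −78 °C) to give 5-[(1S,3S)-3-chloro-1-methoxyhex-5-en-1-yl]-2-[(3R)-hept-1-en-3-yl]-1,3-bis(methoxymethoxy)benzene F7. A 1:1 mixture of 19 and F7 is cyclodimerized under the step 12 conditions. This gives the mixed (E,E)-diene macrocycle F8 (one C1–OMe, one C1–OH), separable by polarity from 20 and from the bis(methyl ether) diene macrocycle F9; both of these can be re-equilibrated with more monomer. Diimide reduction of F8 under the step 13 conditions comes back to the route at 22.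

Further compounds
F1 | step 11 | (2R,3E)-oct-3-en-2-ol | CCCC/C=C/[C@@H](C)O
F2 | step 11 | (2R,3E)-oct-3-en-2-yl pyridine-2-carboxylate | CCCC/C=C/[C@@H](C)OC(=O)c1ccccn1
F3 | step 11 | bis(bromomagnesium) aryl Grignard reagent derived from 14 | C=CC[C@H](Cl)C[C@H](O[Mg]Br)c1cc(OCOC)c([Mg]Br)c(OCOC)c1
F4 | step 11 | (1S,3S)-3-chloro-1-{3,5-bis(methoxymethoxy)-4-[(2E,4R)-oct-2-en-4-yl]phenyl}hex-5-en-1-ol | C=CC[C@H](Cl)C[C@H](O)c1cc(OCOC)c([C@H](CCCC)/C=C/C)c(OCOC)c1
F5 | step 12 | decanedioate diester of two molecules of 19 (tethered bis-monomer) | C=CC[C@H](Cl)C[C@H](OC(=O)CCCCCCCCC(=O)O[C@@H](C[C@@H](Cl)CC=C)c1cc(OCOC)c([C@H](CCCC)C=C)c(OCOC)c1)c1cc(OCOC)c([C@H](CCCC)C=C)c(OCOC)c1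
F6 | step 12 | decanedioate-bridged [7.7]paracyclophane (E,E)-diene (tethered form of 20) | CCCC[C@@H]1/C=C/C[C@H](Cl)C[C@H](OC(=O)CCCCCCCCC(=O)O3)c2cc(OCOC)c(c(OCOC)c2)[C@H](CCCC)/C=C/C[C@H](Cl)C[C@H]3c2cc(OCOC)c1c(OCOC)c2
F7 | step 14 | 5-[(1S,3S)-3-chloro-1-methoxyhex-5-en-1-yl]-2-[(3R)-hept-1-en-3-yl]-1,3-bis(methoxymethoxy)benzene | C=CC[C@H](Cl)C[C@H](OC)c1cc(OCOC)c([C@H](CCCC)C=C)c(OCOC)c1
F8 | step 14 | mixed [7.7]paracyclophane (E,E)-diene, one C1–OMe and one C1–OH | CCCC[C@@H]1/C=C/C[C@H](Cl)C[C@H](OC)c2cc(OCOC)c(c(OCOC)c2)[C@H](CCCC)/C=C/C[C@H](Cl)C[C@H](O)c2cc(OCOC)c1c(OCOC)c2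
F9 | step 14 | bis(methyl ether) [7.7]paracyclophane (E,E)-diene | CCCC[C@@H]1/C=C/C[C@H](Cl)C[C@H](OC)c2cc(OCOC)c(c(OCOC)c2)[C@H](CCCC)/C=C/C[C@H](Cl)C[C@H](OC)c2cc(OCOC)c1c(OCOC)c2
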